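All runs were computed on assumed constants, noise included.

**First minutes.** In the first minutes of the 30 min run, initiator meets impurity and free monomer together.

common to all: initiator 0.22 mM; impurity 0.12 mM

| charge | free monomer | transfer agent | remark | time |
|---|---|---|---|---|
| cedar | 9 mM | 0.18 mM | run made earlier |  |
| birch | 14 mM | 0.18 mM | run made earlier |  |
| flask | 18 mM | 0.180 mM |  | 30 min |

| run | time / min | monomer in chains / % | free monomer / % |
|---|---|---|---|
| cedar | 3.00 | 3.4 | 82.2 |
| cedar | 6.00 | 5.1 | 63.9 |
| cedar | 10.0 | 4.5 | 51.5 |
| cedar | 12.0 | 5.3 | 44.6 |
| cedar | 15.0 | 6.2 | 38.2 |
| cedar | 20.0 | 7.7 | 26.9 |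
| birch | 1.33 | 2.0 | 90.4 |
| birch | 2.50 | 2.9 | 84.9 |
| birch | 4.00 | 3.4 | 75.4 |
| birch | 6.00 | 5.3 | 67.5 |
| birch | 10.0 | 6.4 | 50.8 |
| birch | 20.0 | 9.3 | 27.5 |

(readings scatter by 1 percentage point)

* average number of monomer units in a chain (chains begun, living or dead) at 30 min
* part of the free monomer that has reacted at 30 min

- the average divides the monomer in chains by the number of chains begun, living and dead together
- candidate steps: free monomer + initiator -> living end + monomer in chains; living end + transfer agent -> dead chain; initiator + impurity -> spent initiator; free monomer + living end -> monomer in chains + living end; free monomer -> uncatalysed product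
- the earlier runs do not show the number of chains; that part of a forecast is a guess

The readings do not count chains, so we assume that impurity takes its 0.12 mM of initiator first and that each initiator left begins one chain. This gives the chains begun, B, the initiator charge minus the impurity charge, 0.100 mM. The average chain length is then monomer in chains divided by B.

**Middle stretch.** Cedar and birch hold 26.9% and 27.5% of their free monomer at 20.0 min, although they were charged with 9 mM and 14 mM. We therefore read the loss as first order. Their mean of 27.2% gives a constant k, the fractional loss per minute, of 0.0651 /min. Monomer in chains averages 8.50% there, so our first round for this flask gives 15.3 units per chain.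

**Last stretch.** With k, this flask keeps 14.2% of its free monomer at 30 min, so about 85.8% has reacted. We put that back in. Between 10.0 min and 20.0 min, cedar's chains took a fraction 0.130 of the free monomer lost. Applied to the monomer still to go, this raises the chain share to 10.2% and the length to 18.3. That assumes the pace holds while transfer agent kills ends, so we take it as the high side.

**The forecast.** It says 17 units and 85% reacted, and it warns: “Chain count is the guess.” Its length lies between our two rounds.

**The flask.** It gives 15.3 units and 85.1% reacted.

    free monomer + initiator → living end + monomer in chains (k = 2.50 /M/s)
    living end + transfer agent → dead chain (kL = 6.30 /M/s)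
    initiator + impurity → spent initiator (k = 1800 /M/s)
    free monomer + living end → monomer in chains + living end, rate k4*[living end]*[free monomer] (k = 1.70 /M/s)
    free monomer → uncatalysed product (k = 9.70 × 10⁻⁴ /s)

**Two routes.** At 8.70 min in this flask, free monomer passes into uncatalysed product 9.2 times as fast as into chains, and at 30.0 min living ends plus dead chains reach 0.102 mM against B of 0.100 mM. In a neighbouring flask with 0.88 mM of initiator, B is 0.760 mM and living ends plus dead chains come to 0.760 mM, while monomer in chains, 52.3%, exceeds uncatalysed product, 45.0%, and the average is 12.4 units.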